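**Numbering.** Ring A: C1 (CO2Me), C2 (Me), C3 (O-aryl), C4 (OH), C5 (Me), C6 (OH). Ring B: C1' (ether O), C2' (CHO), C3' (OH), C4' (Cl), C5' (Me), C6' (CO2H). Compounds 1–27 are defined in the steps and in the compound list; 27 is the target.

## Analysis of the target

Target 27 is an achiral diaryl ether in which two fully substituted benzene rings are joined through one oxygen. It has no stereocentre, so every problem is one of regiochemistry and chemoselectivity. The ether oxygen is flanked by four ortho substituents (C2 and C4 on ring A, C2' and C6' on ring B), which makes a direct Ullmann or SNAr union of two finished arenes the least attractive bond to form. Ring B carries two carbonyl carbons at different oxidation levels (aldehyde at C2', acid at C6'), and ring A a third (the C1 methyl ester) that must stay an ester while C6' ends as the free acid. The sensitive groups are the salicylaldehyde unit, three electron-rich phenols, and the C6' acid, which could close onto the C4 hydroxyl across the ether to a seven-membered lactone under dehydrating conditions. The strategy rests on the pattern of ring B: the C3' hydroxyl and the C1' aryloxy group are meta to each other, the formyl carbon C2' lies between them and C6' is para to the hydroxyl. That is the pattern produced when a vinylketene and an oxygen-substituted alkyne combine to a phenol. The ether C–O bond can therefore be made between a simple ring A phenol and a three-carbon alkyne unit before ring B exists.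

## Retrosynthetic reasoning

**27 ⇒ 26 (masks).** The last cut removes only protecting groups: the three methoxymethyl ethers (C4, C6, C3') and the dimethyl acetal at C2' of acid 26 all fall to aqueous acid in one operation. Leaving this to the end keeps the free phenols, the aldehyde and the acid–phenol pair out of every earlier step. The forward reaction must hydrolyse four acid-labile groups without touching the C1 methyl ester or the diaryl ether.

**26 ⇒ 24 ⇒ 23 (oxidation level at C6').** The carboxyl carbon is traced back to the hydroxymethyl group of 24, stored as the silyl ether in 23. The cut is made here because a carboxyl group on the ketene carbon would change the chemistry of the ring-forming step, whereas a silyloxymethyl group is a spectator there. The forward oxidation must act on the C6' benzylic carbon while C2' stays masked as the acetal; the two carbonyl carbons of ring B are told apart in this way.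

**23 ⇒ 22 ⇒ 21 (C3' oxygen and C4' chlorine).** The C4'–Cl bond is disconnected to the only aromatic C–H of phenol 21, which lies ortho to the free C3' hydroxyl, so the site is fixed by structure. The methoxymethyl group on that hydroxyl is added only after chlorination (22 to 23). It keeps the later oxidation from meeting a free phenol next to an acetal, and it costs no separate deprotection.

**21 ⇒ 9 + 16 (ring B).** Three bonds are cut: C2'–C3', C1'–C6' and C3'–C4'. This turns ring B into ynol ether 9 (C1', C2' and the acetal carbon) and diazo enone 16 (C3', C4', C5', C6' and their substituents) by way of vinylketene 17. The cut is made here because it places five substituents of ring B in one step and moves the hindered ether bond onto an alkyne. The forward reaction must join the acetal-bearing alkyne carbon to the ketene carbonyl carbon and then pass through cyclobutenone 18, dienylketene 19 and dienone 20 to the phenol.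

**9 ⇒ 5 + 7 (ether bond).** The O–C(sp) bond is cut to ring A phenol 5 and dibromoalkene 7. The hindered phenol oxygen is joined to an unhindered vinylic carbon under copper catalysis, and the triple bond then comes from elimination of bromo enol ether 8. Compound 7 goes back by dibromo-olefination to aldehyde 6, which already carries the formyl carbon of the target as its acetal.

**5 ⇒ 3 ⇒ 2 ⇒ 1 (ring A).** The C3–O bond of 5 is traced through aryl formate 4 to the C3 formyl group of 3 and then to the single free ring position of atraric acid 1. Ring A is thus bought complete except for one oxygen. Formylation, protection and aryl migration to oxygen insert that oxygen at the only open carbon and leave the C3 hydroxyl as the one free phenol.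

**16 ⇒ 14 ⇒ 12 + 13 ⇒ 11 ⇒ 10 (ketene precursor).** The diazo group is put on the only enolisable carbon of enone 14 by deacylative diazo transfer through diketone 15. Enone 14 is cut at the acyl–vinyl bond to Weinreb amide 12 and Grignard reagent 13, and 12 goes back through silyl ether 11 to hydroxy ester 10.

## Alternatives that were turned down

**Alternative 1:** The disconnection removes the C2' formyl carbon and the C3' oxygen from diaryl ether A1 (tert-butyl ester at C6', C4' still C–H) and goes back to the ortho-silyl aryl triflate A2. In the forward step a fluoride source converts A2 into the C2'–C3' aryne A3. N,N-Dimethylformamide A4 adds across A3 with its oxygen at C3' and its formyl carbon at C2', and hydrolysis releases the salicylaldehyde A1.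
- For it: the C1' aryloxy group distorts the aryne so that the nucleophilic oxygen attacks C3', the carbon remote from it, so the regiochemistry is well founded. The C6' carbon travels at the acid oxidation level throughout and no late oxidation is needed. Aldehyde and hydroxyl arrive unprotected. On oxidation-state economy this route is stronger than the chosen one.
- Against it: the key step adds one carbon and one oxygen to a ring that must already be complete. A2 is a pentasubstituted arene that has to be built by stepwise substitution. Its ether bond to ring A would have to be made between two di-ortho-substituted arenes (phenol 5 and a ring B halide), which is the hardest bond of the molecule and is not helped by the aryne step.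
- Comparison: the chosen route makes that C–O bond on an alkyne and builds ring B around it. It pays with one late oxidation and offers a convergent union of two short fragments in place of a long linear ring B sequence.

**Alternative 2:** Ring A is cut at C2–C3 and C1–C6. Ring B, complete except for its formyl group, is carried as the aryl ether on the terminus of bis(silyloxy)diene A6, which would undergo [4+2] cycloaddition with methyl but-2-ynoate A7. Elimination of the methoxy group and desilylation then aromatise ring A and give A5.
- For it: the polarity is matched (the oxygen-bearing diene terminus meets the β-carbon of A7). Ring A emerges with all six substituents and both hydroxyls free. Chlorine and the C6' carboxyl are in place from the start, which is stronger than the chosen route on that point.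
- Against it: A7 is a weak dienophile (one ester, β-methyl), and A6 is a tetrasubstituted diene with a bulky aryloxy group on the reacting terminus. The temperatures needed would compete with silyl migration and decomposition of the diene. The C2' formyl group must afterwards be forced onto A5 at a site between two oxygens on a ring deactivated by ester and chlorine, in the presence of the free ring A phenols, and the C3' methyl ether must then be cleaved.
- Comparison: the chosen route pairs an electrophilic ketene with a nucleophilic ynol ether, a fast and polarity-matched addition, and brings the formyl carbon in with the alkyne. It offers a reliable ring-forming event in place of the earlier placement of chlorine and carboxyl.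

**Alternative 3:** Ring B is cut at C1'–C2' and C5'–C6'. The forward step is thermal [4+2] cycloaddition of 4-methoxy-6-methylpyran-2-one A9 with aryloxypropiolate A10 to the bridged lactone A11, followed by decarboxylative cycloreversion to benzoate A8.
- For it: A9 is a cheap commercial compound. The carboxyl carbon is the ester of the alkyne and needs no oxidation. The ether bond is again made on an alkyne, so this route solves the hindered C–O bond as well as the chosen one and reaches its key-step precursors in fewer steps.
- Against it: A10 is a push–pull alkyne whose aryloxy donor lowers its dienophilicity, and A9 is an electron-rich, partly aromatic diene. The pairing would need forcing temperatures that the tert-butyl ester is unlikely to survive. A8 lacks both the C2' formyl group and the C4' chlorine, so two successive electrophilic substitutions must distinguish C2' from C4', both ortho to the methoxy group, before an O-demethylation.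
- Comparison: the chosen route leaves exactly one C–H on ring B, so the substitution that follows has no regiochemical question. It offers this certainty in place of the shorter fragment synthesis.

Key step: step 10

Remark: 2,2-dimethoxyacetaldehyde 6 is sold as an aqueous solution; step 4 assumes that it is first extracted into CH2Cl2 and dried, since the phosphorus ylide does not tolerate water.

## Route

Step 1
Reactants: 1 methyl 2,4-dihydroxy-3,6-dimethylbenzoate (atraric acid)
Product: 2 methyl 3-formyl-4,6-dihydroxy-2,5-dimethylbenzoate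
Conditions: Cl2CHOMe, TiCl4, CH2Cl2, 0 °C to rt; then 1 M HCl
Reagents that add atoms: dichloromethyl methyl ether, COC(Cl)Cl (formyl carbon); water, O (formyl oxygen on hydrolysis)
Why: Rieche formylation; the only free ring position of 1 is ortho to one hydroxyl and para to the other, the titanium phenoxide directs the electrophile there, and hydrolysis of the α-chloro ether gives the aldehyde.

Step 2
Reactants: 2 methyl 3-formyl-4,6-dihydroxy-2,5-dimethylbenzoate
Product: 3 methyl 3-formyl-4,6-bis(methoxymethoxy)-2,5-dimethylbenzoate
Conditions: NaH, MOMCl, DMF, 0 °C to rt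
Reagents that add atoms: chloromethyl methyl ether, COCCl
Why: Williamson-type O-alkylation of both phenoxides; the sodium salts in DMF overcome the hydrogen bonds to the aldehyde and the ester, and 2 has no enolisable position.

Step 3
Reactants: 3 methyl 3-formyl-4,6-bis(methoxymethoxy)-2,5-dimethylbenzoate
Product: 5 methyl 3-hydroxy-4,6-bis(methoxymethoxy)-2,5-dimethylbenzoate, via aryl formate 4 (not isolated)
Conditions: mCPBA, CH2Cl2, 0 °C to rt; then K2CO3 (cat.), MeOH, rt
Reagents that add atoms: 3-chloroperbenzoic acid, OOC(=O)c1cccc(Cl)c1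
Why: Dakin-type Baeyer–Villiger oxidation; the aryl group, with alkoxy donors ortho and para to the formyl carbon, migrates in the Criegee intermediate to give formate 4, and methanolysis frees the phenol while the hindered methyl ester is unchanged in methanol.

Step 4
Reactants: 6 2,2-dimethoxyacetaldehyde
Product: 7 1,1-dibromo-3,3-dimethoxyprop-1-ene
Conditions: CBr4, PPh3, Et3N, CH2Cl2, 0 °C
Reagents that add atoms: carbon tetrabromide, BrC(Br)(Br)Br
Why: Ramirez dibromo-olefination (first stage of the Corey–Fuchs sequence), a Wittig reaction of Ph3P=CBr2; Et3N buffers the acidic phosphorus by-products so that the acetal survives.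

Step 5
Reactants: 5 methyl 3-hydroxy-4,6-bis(methoxymethoxy)-2,5-dimethylbenzoate; 7 1,1-dibromo-3,3-dimethoxyprop-1-ene
Product: 9 methyl 3-[(3,3-dimethoxyprop-1-yn-1-yl)oxy]-4,6-bis(methoxymethoxy)-2,5-dimethylbenzoate, via bromo enol ether 8 (not isolated)
Conditions: CuI (cat.), 2,2'-bipyridine (cat.), K3PO4, toluene, 110 °C; then KOtBu, 1,4-dioxane, rt
Reagents that add atoms: none
Why: Ullmann-type copper-catalysed vinylic C–O coupling of a phenol with a 1,1-dibromoalkene, in which the C–Br bond trans to the substituent reacts and should give the (Z)-bromo enol ether 8, followed by anti dehydrobromination to the aryl ynol ether; the di-ortho-substituted methyl ester and the acetal offer no site to KOtBu at room temperature.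

Step 6
Reactants: 10 methyl 3-hydroxypropanoate
Product: 11 methyl 3-[(tert-butyldimethylsilyl)oxy]propanoate
Conditions: TBSCl, imidazole, DMF, rt
Reagents that add atoms: tert-butyldimethylsilyl chloride, CC(C)(C)[Si](C)(C)Cl
Why: Standard silylation of a primary alcohol; imidazole activates the silyl chloride and takes up HCl.

Step 7
Reactants: 11 methyl 3-[(tert-butyldimethylsilyl)oxy]propanoate
Product: 12 3-[(tert-butyldimethylsilyl)oxy]-N-methoxy-N-methylpropanamide
Conditions: MeNH(OMe)·HCl, iPrMgCl, THF, −20 °C to 0 °C
Reagents that add atoms: N,O-dimethylhydroxylamine hydrochloride, CNOC.Cl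
Why: Weinreb amide formation by aminolysis of the ester with the chloromagnesium amide; the low temperature and the weakly basic amide avoid β-elimination of the silyloxy group.

Step 8
Reactants: 12 3-[(tert-butyldimethylsilyl)oxy]-N-methoxy-N-methylpropanamide; 13 isopropenylmagnesium bromide
Product: 14 1-[(tert-butyldimethylsilyl)oxy]-4-methylpent-4-en-3-one
Conditions: THF, 0 °C; cold aq. NH4Cl
Reagents that add atoms: none
Why: Weinreb ketone synthesis; the chelated tetrahedral magnesium adduct persists until work-up, so the Grignard reagent adds once, and a cold quench limits conjugate addition of the released amine to the α-substituted enone.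

Step 9
Reactants: 14 1-[(tert-butyldimethylsilyl)oxy]-4-methylpent-4-en-3-one
Product: 16 1-[(tert-butyldimethylsilyl)oxy]-2-diazo-4-methylpent-4-en-3-one, via trifluoroacetyl diketone 15 (not isolated)
Conditions: LiN(SiMe3)2, THF, −78 °C; CF3CO2CH2CF3, −78 °C; aq. HCl work-up; then MsN3, Et3N, H2O (1 equiv), MeCN, rt
Reagents that add atoms: 2,2,2-trifluoroethyl trifluoroacetate, O=C(OCC(F)(F)F)C(F)(F)F (trifluoroacetyl group of 15 only); methanesulfonyl azide, CS(=O)(=O)N=[N+]=[N-] (both diazo nitrogens of 16)
Why: Detrifluoroacetylative (deacylative) diazo transfer; kinetic enolisation at the only α-CH2 and C-trifluoroacetylation give 15, the sulfonyl azide attacks the activated carbon, and the trifluoroacetyl group leaves as the N-acyl sulfonamide; −78 °C keeps the β-silyloxy enolate from eliminating.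

Step 10
Reactants: 9 methyl 3-[(3,3-dimethoxyprop-1-yn-1-yl)oxy]-4,6-bis(methoxymethoxy)-2,5-dimethylbenzoate; 16 1-[(tert-butyldimethylsilyl)oxy]-2-diazo-4-methylpent-4-en-3-one
Product: 21 methyl 3-[6-{[(tert-butyldimethylsilyl)oxy]methyl}-2-(dimethoxymethyl)-3-hydroxy-5-methylphenoxy]-4,6-bis(methoxymethoxy)-2,5-dimethylbenzoate, via vinylketene 17 (not isolated), via vinylcyclobutenone 18 (not isolated), via dienylketene 19 (not isolated), via cyclohexadienone 20 (not isolated)
Conditions: hν (medium-pressure Hg lamp, Pyrex, >300 nm), ClCH2CH2Cl, rt, 16 (1.5–2 equiv) added in portions; then 80 °C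
Reagents that add atoms: none
Why: Danheiser benzannulation in its photochemical Wolff form, here with an aryl ynol ether in the role usually taken by alkoxy- and silyloxyalkynes. Irradiation of 16 expels N2 and 1,2-shift of the isopropenyl group gives vinylketene 17. The ether oxygen of 9 makes the acetal-bearing alkyne carbon the nucleophilic one, so it bonds to the ketene carbonyl carbon (C2'–C3') and the aryloxy-bearing carbon bonds to the ketene α-carbon (C1'–C6') in a polar [2+2] addition that gives racemic 4-vinylcyclobutenone 18. Conrotatory 4π opening of 18 gives dienylketene 19, and thermal disrotatory 6π electrocyclisation joins the ketene carbon to the terminal CH2 (C3'–C4'), which closes the six-membered carbocycle as dienone 20; tautomerisation gives phenol 21. No stereocentre is kept, since the quaternary carbon of 18 is lost on ring opening. The step needs the [2+2] regiochemistry, which the polarisation of the ynol ether secures and which places aryloxy meta to the new hydroxyl, and it needs Wolff rearrangement to win over 1,2-hydrogen shift of the acyl carbene toward the CH2OSi group, which direct excitation without a metal catalyst favours. Because the oxygen substituent of 9 is an aryl group with both ortho positions blocked, there is no O-alkyl C–H for retro-ene loss of an alkene, so 9 tolerates the 80 °C that completes the cascade. Any 21 that is O-acylated by surplus 17 is returned by brief K2CO3/MeOH treatment of the crude product.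

Step 11
Reactants: 21 methyl 3-[6-{[(tert-butyldimethylsilyl)oxy]methyl}-2-(dimethoxymethyl)-3-hydroxy-5-methylphenoxy]-4,6-bis(methoxymethoxy)-2,5-dimethylbenzoate
Product: 22 methyl 3-[6-{[(tert-butyldimethylsilyl)oxy]methyl}-4-chloro-2-(dimethoxymethyl)-3-hydroxy-5-methylphenoxy]-4,6-bis(methoxymethoxy)-2,5-dimethylbenzoate
Conditions: NCS (1.05 equiv), MeCN, 0 °C to rt
Reagents that add atoms: N-chlorosuccinimide, O=C1CCC(=O)N1Cl
Why: Electrophilic aromatic chlorination; C4' is the only aromatic C–H in 21 and lies ortho to the free hydroxyl, so site selectivity is structural, and NCS is neutral enough for the acetal, the silyl ether and the methoxymethyl ethers.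

Step 12
Reactants: 22 methyl 3-[6-{[(tert-butyldimethylsilyl)oxy]methyl}-4-chloro-2-(dimethoxymethyl)-3-hydroxy-5-methylphenoxy]-4,6-bis(methoxymethoxy)-2,5-dimethylbenzoate
Product: 23 methyl 3-[6-{[(tert-butyldimethylsilyl)oxy]methyl}-4-chloro-2-(dimethoxymethyl)-3-(methoxymethoxy)-5-methylphenoxy]-4,6-bis(methoxymethoxy)-2,5-dimethylbenzoate
Conditions: NaH, MOMCl, DMF, 0 °C
Reagents that add atoms: chloromethyl methyl ether, COCCl
Why: Williamson-type protection of the remaining phenol; as a methoxymethyl ether it no longer assists ionisation of the neighbouring acetal, it offers no oxidisable phenol in step 14, and it leaves in the final step without an extra operation.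

Step 13
Reactants: 23 methyl 3-[6-{[(tert-butyldimethylsilyl)oxy]methyl}-4-chloro-2-(dimethoxymethyl)-3-(methoxymethoxy)-5-methylphenoxy]-4,6-bis(methoxymethoxy)-2,5-dimethylbenzoate
Product: 24 methyl 3-[4-chloro-2-(dimethoxymethyl)-6-(hydroxymethyl)-3-(methoxymethoxy)-5-methylphenoxy]-4,6-bis(methoxymethoxy)-2,5-dimethylbenzoate
Conditions: Bu4NF, THF, 0 °C to rt
Reagents that add atoms: none
Why: Fluoride-induced desilylation driven by the Si–F bond; ester, acetal, aryl chloride and methoxymethyl ethers are inert to Bu4NF at this temperature.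

Step 14
Reactants: 24 methyl 3-[4-chloro-2-(dimethoxymethyl)-6-(hydroxymethyl)-3-(methoxymethoxy)-5-methylphenoxy]-4,6-bis(methoxymethoxy)-2,5-dimethylbenzoate
Product: 26 5-chloro-3-(dimethoxymethyl)-2-[3-(methoxycarbonyl)-4,6-bis(methoxymethoxy)-2,5-dimethylphenoxy]-4-(methoxymethoxy)-6-methylbenzoic acid, via aldehyde 25 (not isolated)
Conditions: TEMPO (cat.), NaOCl (cat.), NaClO2, MeCN/phosphate buffer (pH 6.7), 35 °C; Na2SO3 quench, then pH 4 at 0 °C
Reagents that add atoms: sodium chlorite, [Na+].[O-]Cl=O
Why: TEMPO/chlorite oxidation (Anelli-type oxoammonium cycle with a Pinnick-type second stage); the oxoammonium ion takes the primary benzylic alcohol to aldehyde 25 and chlorite takes 25 to the acid while regenerating hypochlorite, the near-neutral buffer keeps the dimethyl acetal intact so that C2' cannot be oxidised, and both rings are fully substituted so ring chlorination is excluded.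

Step 15
Reactants: 26 5-chloro-3-(dimethoxymethyl)-2-[3-(methoxycarbonyl)-4,6-bis(methoxymethoxy)-2,5-dimethylphenoxy]-4-(methoxymethoxy)-6-methylbenzoic acid
Product: 27 5-chloro-2-[4,6-dihydroxy-3-(methoxycarbonyl)-2,5-dimethylphenoxy]-3-formyl-4-hydroxy-6-methylbenzoic acid (target)
Conditions: 3 M HCl (aq)/THF 1:1, 45 °C
Reagents that add atoms: water, O (formyl oxygen)
Why: Acid-catalysed hydrolysis of the dimethyl acetal and of the three methoxymethyl ethers through oxocarbenium ions; water as the only hydroxylic component prevents esterification of the hindered acid and closure of the seven-membered lactone, and the di-ortho-substituted methyl ester is stable to dilute acid.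

## Compound list

1 | methyl 2,4-dihydroxy-3,6-dimethylbenzoate (atraric acid) | COC(=O)c1c(C)cc(O)c(C)c1O | starting material
2 | methyl 3-formyl-4,6-dihydroxy-2,5-dimethylbenzoate | COC(=O)c1c(C)c(C=O)c(O)c(C)c1O | intermediate
3 | methyl 3-formyl-4,6-bis(methoxymethoxy)-2,5-dimethylbenzoate | COC(=O)c1c(C)c(C=O)c(OCOC)c(C)c1OCOC | intermediate
4 | methyl 3-(formyloxy)-4,6-bis(methoxymethoxy)-2,5-dimethylbenzoate | COC(=O)c1c(C)c(OC=O)c(OCOC)c(C)c1OCOC | intermediate
5 | methyl 3-hydroxy-4,6-bis(methoxymethoxy)-2,5-dimethylbenzoate | COC(=O)c1c(C)c(O)c(OCOC)c(C)c1OCOC | intermediate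
6 | 2,2-dimethoxyacetaldehyde | COC(OC)C=O | starting material
7 | 1,1-dibromo-3,3-dimethoxyprop-1-ene | COC(OC)C=C(Br)Br | intermediate
8 | methyl 3-{[(1Z)-1-bromo-3,3-dimethoxyprop-1-en-1-yl]oxy}-4,6-bis(methoxymethoxy)-2,5-dimethylbenzoate | COC(OC)/C=C(\Br)Oc1c(C)c(C(=O)OC)c(OCOC)c(C)c1OCOC | intermediate
9 | methyl 3-[(3,3-dimethoxyprop-1-yn-1-yl)oxy]-4,6-bis(methoxymethoxy)-2,5-dimethylbenzoate | COC(=O)c1c(C)c(OC#CC(OC)OC)c(OCOC)c(C)c1OCOC | intermediate
10 | methyl 3-hydroxypropanoate | OCCC(=O)OC | starting material
11 | methyl 3-[(tert-butyldimethylsilyl)oxy]propanoate | COC(=O)CCO[Si](C)(C)C(C)(C)C | intermediate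
12 | 3-[(tert-butyldimethylsilyl)oxy]-N-methoxy-N-methylpropanamide | CON(C)C(=O)CCO[Si](C)(C)C(C)(C)C | intermediate
13 | isopropenylmagnesium bromide | C=C(C)[Mg]Br | starting material
14 | 1-[(tert-butyldimethylsilyl)oxy]-4-methylpent-4-en-3-one | CC(=C)C(=O)CCO[Si](C)(C)C(C)(C)C | intermediate
15 | 3-{[(tert-butyldimethylsilyl)oxy]methyl}-1,1,1-trifluoro-5-methylhex-5-ene-2,4-dione (racemic) | CC(=C)C(=O)C(CO[Si](C)(C)C(C)(C)C)C(=O)C(F)(F)F | intermediate
16 | 1-[(tert-butyldimethylsilyl)oxy]-2-diazo-4-methylpent-4-en-3-one | CC(=C)C(=O)C(=[N+]=[N-])CO[Si](C)(C)C(C)(C)C | intermediate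
17 | 2-{[(tert-butyldimethylsilyl)oxy]methyl}-3-methylbuta-1,3-dien-1-one | CC(=C)C(=C=O)CO[Si](C)(C)C(C)(C)C | intermediate
18 | methyl 3-{[4-{[(tert-butyldimethylsilyl)oxy]methyl}-2-(dimethoxymethyl)-3-oxo-4-(prop-1-en-2-yl)cyclobut-1-en-1-yl]oxy}-4,6-bis(methoxymethoxy)-2,5-dimethylbenzoate (racemic) | COC(=O)c1c(C)c(OC2=C(C(OC)OC)C(=O)C2(CO[Si](C)(C)C(C)(C)C)C(C)=C)c(OCOC)c(C)c1OCOC | intermediate
19 | methyl 3-{[(3Z)-4-{[(tert-butyldimethylsilyl)oxy]methyl}-2-(dimethoxymethyl)-5-methyl-1-oxohexa-1,3,5-trien-3-yl]oxy}-4,6-bis(methoxymethoxy)-2,5-dimethylbenzoate | COC(=O)c1c(C)c(O/C(C(=C=O)C(OC)OC)=C(\CO[Si](C)(C)C(C)(C)C)C(C)=C)c(OCOC)c(C)c1OCOC | intermediate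
20 | methyl 3-{[6-{[(tert-butyldimethylsilyl)oxy]methyl}-2-(dimethoxymethyl)-5-methyl-3-oxocyclohexa-1,5-dien-1-yl]oxy}-4,6-bis(methoxymethoxy)-2,5-dimethylbenzoate | COC(=O)c1c(C)c(OC2=C(C(OC)OC)C(=O)CC(C)=C2CO[Si](C)(C)C(C)(C)C)c(OCOC)c(C)c1OCOC | intermediate
21 | methyl 3-[6-{[(tert-butyldimethylsilyl)oxy]methyl}-2-(dimethoxymethyl)-3-hydroxy-5-methylphenoxy]-4,6-bis(methoxymethoxy)-2,5-dimethylbenzoate | COC(=O)c1c(C)c(Oc2c(C(OC)OC)c(O)cc(C)c2CO[Si](C)(C)C(C)(C)C)c(OCOC)c(C)c1OCOC | intermediate
22 | methyl 3-[6-{[(tert-butyldimethylsilyl)oxy]methyl}-4-chloro-2-(dimethoxymethyl)-3-hydroxy-5-methylphenoxy]-4,6-bis(methoxymethoxy)-2,5-dimethylbenzoate | COC(=O)c1c(C)c(Oc2c(C(OC)OC)c(O)c(Cl)c(C)c2CO[Si](C)(C)C(C)(C)C)c(OCOC)c(C)c1OCOC | intermediate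
23 | methyl 3-[6-{[(tert-butyldimethylsilyl)oxy]methyl}-4-chloro-2-(dimethoxymethyl)-3-(methoxymethoxy)-5-methylphenoxy]-4,6-bis(methoxymethoxy)-2,5-dimethylbenzoate | COC(=O)c1c(C)c(Oc2c(C(OC)OC)c(OCOC)c(Cl)c(C)c2CO[Si](C)(C)C(C)(C)C)c(OCOC)c(C)c1OCOC | intermediate
24 | methyl 3-[4-chloro-2-(dimethoxymethyl)-6-(hydroxymethyl)-3-(methoxymethoxy)-5-methylphenoxy]-4,6-bis(methoxymethoxy)-2,5-dimethylbenzoate | COC(=O)c1c(C)c(Oc2c(C(OC)OC)c(OCOC)c(Cl)c(C)c2CO)c(OCOC)c(C)c1OCOC | intermediate
25 | methyl 3-[4-chloro-2-(dimethoxymethyl)-6-formyl-3-(methoxymethoxy)-5-methylphenoxy]-4,6-bis(methoxymethoxy)-2,5-dimethylbenzoate | COC(=O)c1c(C)c(Oc2c(C(OC)OC)c(OCOC)c(Cl)c(C)c2C=O)c(OCOC)c(C)c1OCOC | intermediate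
26 | 5-chloro-3-(dimethoxymethyl)-2-[3-(methoxycarbonyl)-4,6-bis(methoxymethoxy)-2,5-dimethylphenoxy]-4-(methoxymethoxy)-6-methylbenzoic acid | COC(=O)c1c(C)c(Oc2c(C(OC)OC)c(OCOC)c(Cl)c(C)c2C(=O)O)c(OCOC)c(C)c1OCOC | intermediate
27 | 5-chloro-2-[4,6-dihydroxy-3-(methoxycarbonyl)-2,5-dimethylphenoxy]-3-formyl-4-hydroxy-6-methylbenzoic acid | COC(=O)c1c(C)c(Oc2c(C=O)c(O)c(Cl)c(C)c2C(=O)O)c(O)c(C)c1O | target

## Step count and risks

Total step count: 15. Longest linear sequence: 10 steps (steps 1, 2, 3, 5, 10, 11, 12, 13, 14, 15 from compound 1; the branch through steps 6, 7, 8, 9 from compound 10 is equally long).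

**Step 10 (key step).**
- Risk: 1,2-hydrogen migration in the acyl carbene may compete with the Wolff shift, because the hydrogens of the CH2OSi group are activated by the adjacent oxygen. The aryl ynol ether is also less nucleophilic than an alkyl or silyl ynol ether, so capture of 17 may be slow enough for the ketene to dimerise or to acylate the product.
- Fallback: it generates the same vinylketene thermally, with no carbene on the path; it sets out from ynol ether 9 and comes back to the route at 21.
  - But-2-yn-1-ol is silylated (TBSCl, imidazole) to tert-butyl(but-2-yn-1-yloxy)dimethylsilane F1.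
  - Dichloroketene (Cl3CCOCl, Zn–Cu couple, Et2O) should add to F1 to give 2-{[(tert-butyldimethylsilyl)oxy]methyl}-4,4-dichloro-3-methylcyclobut-2-en-1-one F2. The methyl-bearing alkyne carbon is the better cation-stabilising terminus and should end β to the carbonyl, but a regioisomer may have to be removed.
  - Zn dust in AcOH/TMEDA removes both chlorines and gives 2-{[(tert-butyldimethylsilyl)oxy]methyl}-3-methylcyclobut-2-en-1-one F3.
  - Heating F3 with 9 in toluene at 80–110 °C opens the four-membered ring to 17, which then follows the same path through 18, 19 and 20 to 21.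

**Step 5.**
- Risk: the phenol of 5 has two ortho substituents, so the copper-mediated C–O bond formation may be slow. A second phenoxide may then displace the remaining bromide, or the base may degrade bromo enol ether 8 before elimination.
- Fallback: it makes the C–O bond by SN2 alkylation and the triple bond by elimination of an enol triflate; it sets out from 5 and comes back at 9.
  - 5 is alkylated with 3-bromo-1,1-dimethoxypropan-2-one (K2CO3, acetone) to the aryloxy ketone methyl 3-(3,3-dimethoxy-2-oxopropoxy)-4,6-bis(methoxymethoxy)-2,5-dimethylbenzoate F4.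
  - LiN(SiMe3)2 and then PhNTf2 in THF at −78 °C deprotonate the more acidic ArOCH2 position and give the (Z)-enol triflate F5.
  - KOtBu in THF at −78 to 0 °C eliminates triflate anti to the vinylic hydrogen and gives 9.

**Step 9.**
- Risk: the enolate of 14, or the anion of diketone 15, may expel the β-silyloxy group (E1cB). O-trifluoroacetylation may also leave the carbon unactivated for diazo transfer.
- Fallback: it introduces the silyloxymethyl carbon after the diazo group, so that no enolate with a β-leaving group is formed; it sets out from isopropenylmagnesium bromide 13 and comes back at 16.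
  - 13 is acetylated with N-methoxy-N-methylacetamide to 3-methylbut-3-en-2-one F6 (this ketone can also be bought).
  - LiN(SiMe3)2 and CF3CO2CH2CF3 give the diketone 1,1,1-trifluoro-5-methylhex-5-ene-2,4-dione F7.
  - MsN3, Et3N and H2O in MeCN give 1-diazo-3-methylbut-3-en-2-one F8.
  - DBU-catalysed aldol-type addition of F8 to formaldehyde (paraformaldehyde, MeCN) gives 2-diazo-1-hydroxy-4-methylpent-4-en-3-one F9.
  - TBSCl and imidazole convert F9 into 16.

**Step 14.**
- Risk: chlorite addition to aldehyde 25 may be slow at neutral pH because the formyl group has two ortho substituents, so the oxidation may stall. Lowering the pH to speed it up risks hydrolysis of the dimethyl acetal and over-oxidation at C2'.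
- Fallback: it changes the mask at C2' to a hydrolysis-resistant cyclic acetal and oxidises in two separate stages; it sets out from 23 and comes back to the route at 27.
  - Transacetalisation of 23 with 2,2-dimethylpropane-1,3-diol (PPTS cat., toluene, 45 °C, reduced pressure) gives the 5,5-dimethyl-1,3-dioxane silyl ether F10.
  - Bu4NF gives the benzylic alcohol F11.
  - Dess–Martin periodinane with NaHCO3 gives the aldehyde F12.
  - A standard Pinnick oxidation (NaClO2, NaH2PO4, 2-methylbut-2-ene, tBuOH/H2O) gives the acid F13.
  - 6 M HCl (aq)/THF at 50 °C removes the dioxane and the three methoxymethyl ethers to give 27.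

## Further compounds

F1 | step 10 | tert-butyl(but-2-yn-1-yloxy)dimethylsilane | CC#CCO[Si](C)(C)C(C)(C)C
F2 | step 10 | 2-{[(tert-butyldimethylsilyl)oxy]methyl}-4,4-dichloro-3-methylcyclobut-2-en-1-one | CC1=C(CO[Si](C)(C)C(C)(C)C)C(=O)C1(Cl)Cl
F3 | step 10 | 2-{[(tert-butyldimethylsilyl)oxy]methyl}-3-methylcyclobut-2-en-1-one | CC1=C(CO[Si](C)(C)C(C)(C)C)C(=O)C1
F4 | step 5 | methyl 3-(3,3-dimethoxy-2-oxopropoxy)-4,6-bis(methoxymethoxy)-2,5-dimethylbenzoate | COC(=O)c1c(C)c(OCC(=O)C(OC)OC)c(OCOC)c(C)c1OCOC
F5 | step 5 | methyl 3-{[(1Z)-3,3-dimethoxy-2-{[(trifluoromethyl)sulfonyl]oxy}prop-1-en-1-yl]oxy}-4,6-bis(methoxymethoxy)-2,5-dimethylbenzoate | COC(=O)c1c(C)c(O/C=C(\OS(=O)(=O)C(F)(F)F)C(OC)OC)c(OCOC)c(C)c1OCOC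
F6 | step 9 | 3-methylbut-3-en-2-one | CC(=C)C(C)=O
F7 | step 9 | 1,1,1-trifluoro-5-methylhex-5-ene-2,4-dione | CC(=C)C(=O)CC(=O)C(F)(F)F
F8 | step 9 | 1-diazo-3-methylbut-3-en-2-one | CC(=C)C(=O)C=[N+]=[N-]
F9 | step 9 | 2-diazo-1-hydroxy-4-methylpent-4-en-3-one | CC(=C)C(=O)C(=[N+]=[N-])CO
F10 | step 14 | methyl 3-[6-{[(tert-butyldimethylsilyl)oxy]methyl}-4-chloro-2-(5,5-dimethyl-1,3-dioxan-2-yl)-3-(methoxymethoxy)-5-methylphenoxy]-4,6-bis(methoxymethoxy)-2,5-dimethylbenzoate | COC(=O)c1c(C)c(Oc2c(C3OCC(C)(C)CO3)c(OCOC)c(Cl)c(C)c2CO[Si](C)(C)C(C)(C)C)c(OCOC)c(C)c1OCOC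
F11 | step 14 | methyl 3-[4-chloro-2-(5,5-dimethyl-1,3-dioxan-2-yl)-6-(hydroxymethyl)-3-(methoxymethoxy)-5-methylphenoxy]-4,6-bis(methoxymethoxy)-2,5-dimethylbenzoate | COC(=O)c1c(C)c(Oc2c(C3OCC(C)(C)CO3)c(OCOC)c(Cl)c(C)c2CO)c(OCOC)c(C)c1OCOC
F12 | step 14 | methyl 3-[4-chloro-2-(5,5-dimethyl-1,3-dioxan-2-yl)-6-formyl-3-(methoxymethoxy)-5-methylphenoxy]-4,6-bis(methoxymethoxy)-2,5-dimethylbenzoate | COC(=O)c1c(C)c(Oc2c(C3OCC(C)(C)CO3)c(OCOC)c(Cl)c(C)c2C=O)c(OCOC)c(C)c1OCOC
F13 | step 14 | 5-chloro-3-(5,5-dimethyl-1,3-dioxan-2-yl)-2-[3-(methoxycarbonyl)-4,6-bis(methoxymethoxy)-2,5-dimethylphenoxy]-4-(methoxymethoxy)-6-methylbenzoic acid | COC(=O)c1c(C)c(Oc2c(C3OCC(C)(C)CO3)c(OCOC)c(Cl)c(C)c2C(=O)O)c(OCOC)c(C)c1OCOC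
A1 | alternative 1 | tert-butyl 3-formyl-4-hydroxy-2-[3-(methoxycarbonyl)-4,6-bis(methoxymethoxy)-2,5-dimethylphenoxy]-6-methylbenzoate | COC(=O)c1c(C)c(Oc2c(C=O)c(O)cc(C)c2C(=O)OC(C)(C)C)c(OCOC)c(C)c1OCOC
A2 | alternative 1 | tert-butyl 2-[3-(methoxycarbonyl)-4,6-bis(methoxymethoxy)-2,5-dimethylphenoxy]-6-methyl-4-{[(trifluoromethyl)sulfonyl]oxy}-3-(trimethylsilyl)benzoate | COC(=O)c1c(C)c(Oc2c([Si](C)(C)C)c(OS(=O)(=O)C(F)(F)F)cc(C)c2C(=O)OC(C)(C)C)c(OCOC)c(C)c1OCOC
A3 | alternative 1 | tert-butyl 3,4-didehydro-2-[3-(methoxycarbonyl)-4,6-bis(methoxymethoxy)-2,5-dimethylphenoxy]-6-methylbenzoate (aryne) | COC(=O)c1c(C)c(OC2=C(C(=O)OC(C)(C)C)C(C)=CC#C2)c(OCOC)c(C)c1OCOC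
A4 | alternative 1 | N,N-dimethylformamide | CN(C)C=O
A5 | alternative 2 | methyl 3-[2-(tert-butoxycarbonyl)-4-chloro-5-methoxy-3-methylphenoxy]-4,6-dihydroxy-2,5-dimethylbenzoate | COC(=O)c1c(C)c(Oc2cc(OC)c(Cl)c(C)c2C(=O)OC(C)(C)C)c(O)c(C)c1O
A6 | alternative 2 | tert-butyl 3-chloro-4-methoxy-6-({4-methoxy-3-methyl-2,4-bis[(trimethylsilyl)oxy]buta-1,3-dien-1-yl}oxy)-2-methylbenzoate (double-bond geometry not fixed) | COC(O[Si](C)(C)C)=C(C)C(O[Si](C)(C)C)=COc1cc(OC)c(Cl)c(C)c1C(=O)OC(C)(C)C
A7 | alternative 2 | methyl but-2-ynoate | CC#CC(=O)OC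
A8 | alternative 3 | tert-butyl 4-methoxy-2-[3-(methoxycarbonyl)-4,6-bis(methoxymethoxy)-2,5-dimethylphenoxy]-6-methylbenzoate | COC(=O)c1c(C)c(Oc2cc(OC)cc(C)c2C(=O)OC(C)(C)C)c(OCOC)c(C)c1OCOC
A9 | alternative 3 | 4-methoxy-6-methyl-2H-pyran-2-one | COc1cc(C)oc(=O)c1
A10 | alternative 3 | methyl 3-[(3-tert-butoxy-3-oxoprop-1-yn-1-yl)oxy]-4,6-bis(methoxymethoxy)-2,5-dimethylbenzoate | COC(=O)c1c(C)c(OC#CC(=O)OC(C)(C)C)c(OCOC)c(C)c1OCOC
A11 | alternative 3 | tert-butyl 8-methoxy-5-[3-(methoxycarbonyl)-4,6-bis(methoxymethoxy)-2,5-dimethylphenoxy]-1-methyl-3-oxo-2-oxabicyclo[2.2.2]octa-5,7-diene-6-carboxylate (racemic) | O=C1OC2(C)C=C(OC)C1C(Oc3c(C)c(C(=O)OC)c(OCOC)c(C)c3OCOC)=C2C(=O)OC(C)(C)C
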